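I had no rate constants for this flask, so I read one quantity from your two runs.

the same everywhere: free catalyst 2.5 mM
- Monday's: starting material 0.050 M; reagent 0.090 M; second substrate 0.050 M; temperature 60 °C; run made earlier
- Saturday's: starting material 0.075 M; reagent 0.090 M; second substrate 0.050 M; temperature 60 °C; run made earlier
- ochre: starting material 0.050 M; reagent 0.0900 M; second substrate 0.0500 M; temperature 60 °C; everything together at the start; time 10 d
- grey: starting material 0.050 M (fed, over 50 h); reagent 0.0900 M; second substrate 0.0500 M; temperature 60 °C; all else is in the flask from the start; the feed brings no volume worth counting; time 10 d
- teal: starting material 0.050 M; reagent 0.0900 M; second substrate 0.0500 M (in portions, 2, over 50 h); temperature 60 °C; first portion at the start, last at 50 h; time 10 d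
- red: starting material 0.050 M; reagent 0.0900 M; second substrate 0.0500 M (fed, over 50 h); the addition at 30 °C, then warmed to 60 °C; the feed brings no volume worth counting; time 10 d

Monday's run (percent of the starting material charged)

| time / d | isomer of the product / % | target / % |
|---|---|---|
| 0.833 | 8 | 55 |
| 1.67 | 14 | 56 |
| 4.00 | 15 | 53 |
| 10.0 | 16 | 54 |

Saturday's run (percent of the starting material charged)

| time / h | isomer of the product / % | target / % |
|---|---|---|
| 6.00 | 2 | 40 |
| 15.0 | 4 | 43 |
| 30.0 | 10 | 43 |
| 50.0 | 13 | 42 |

(each reading ± 1.5 percentage points)

- the earlier runs do not show what temperature does; that part of a forecast is a guess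

1. which flask leads in amount of isomer of the product, in percent of the starting material charged ("all alike" within 1.5 percentage points) (ochre / grey / teal / red / all alike)
2. how much isomer of the product is there at the end, in percent of the starting material charged: ochre
3. how much isomer of the product is there at the end, in percent of the starting material charged: grey
4. how much isomer of the product is there at the end, in percent of the starting material charged: teal
5. how much isomer of the product is there at the end, in percent of the starting material charged: red

I counted turnovers. Let x be the isomer of the product over the target at the end, roughly the isomerisations each target molecule met on the free catalyst. Monday's last readings gave x = 0.296. Saturday's last reading gave 0.310, about the same, though its charge of starting material was larger.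

Monday's isomer moved from 15% to 16% between 4.00 d and 10.0 d, while target stood near 54%. So I took it that the free catalyst was dying. Monday's isomer stood at half of its last reading at 20 h, which I read, within the scatter, as the half-life of the free catalyst, giving a decay time τ = 28.8 h.

Grey's feed of 50 h outlasts that half-life. If the free catalyst decays with that τ, material arriving evenly over a feed time t_f keeps a mean share w = (τ/t_f)(1 − exp(−t_f/τ)) of the exposure that material present from the start gets, here 0.475. So I expected x = 0.141 in grey and about 7.60% isomer, against the 16% read on Monday, whose recipe ochre repeats. Teal and red have their starting material in early, so I kept Monday's x for them and set no level for red, whose temperature step is a guess.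

Your forecast parted from my reckoning on grey: ochre 16%, grey 16%, teal 16%, red 16%, so all alike, since “Ten days is long enough for any feed delay to wash out”.

The flasks gave ochre 14.6%, grey 4.89%, teal 17.9% and red 21.3%, so red led.

    starting material + reagent + free catalyst → free catalyst + target (k = 1800 M⁻² h⁻¹, Ea = 56.0 kJ mol⁻¹)
    second substrate + reagent + free catalyst → free catalyst + second product (k = 9000 M⁻² h⁻¹, Ea = 55.0 kJ mol⁻¹)
    free catalyst → spent catalyst A (k = 0.0500 h⁻¹, Ea = 117 kJ mol⁻¹)
    free catalyst + target → spent catalyst B (k = 0.450 M⁻¹ h⁻¹, Ea = 78.0 kJ mol⁻¹)
    target + free catalyst ⇌ isomer of the product + free catalyst, rate k5*[free catalyst]*[target] forward; the back reaction follows from the equilibrium constant (K = 2.40, k = 8.00 M⁻¹ h⁻¹, Ea = 69.0 kJ mol⁻¹, ΔH = 19.0 kJ mol⁻¹)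
    (constants at 60 °C)

Grey's x came to 0.124, near my 0.141, but its isomer fell short of my 7.60%, with target ending at 39.5%. Red, the second flask, gave x = 0.362, above Monday's 0.296. The step from free catalyst to spent catalyst A was the largest single effect on the gap in isomer between red and grey: without it the gap fell from 16 percentage points to 2.2 points. In red at 1.32 d, still cold, that step taken alone gave free catalyst a half-life of 38 d, against 0.58 d as charged in ochre.

Readings and results were generated by integration with made-up constants; the scatter is artificial.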